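## Retrosynthetic overview

1. Last strategic bond C7–C8: the α‑methylene ketone precursor of the target is cut into a cyclohexyl alkenyl triflate (ring half) and a C8–C11 lactol (side‑chain half). A light‑driven nickel coupling joins them, then the C10 hydroxyl directs a syn reduction that sets C8.
2. Ring half: all ring carbons, the C4 methyl, C1 and C7 come from (S)‑(+)‑carvone 1. The ring oxygens are added to the intact ring in the order C2 (singlet‑oxygen γ‑oxygenation), C6 (α′‑hydroxylation, then inversion), C5 (Luche reduction), C3/C4 (directed epoxidation, angelate opening).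
3. Side‑chain half: C8–C11 with the C10 stereocenter from L‑malic acid 2.
4. Rings: no carbocycle is built; the cyclohexane of 1 is kept throughout. Only auxiliary heterocycles are made, in the order dioxolanone, γ‑lactone, lactol (side chain) and, transiently, the C3–C4 epoxide.

Assumption: the target is taken exactly as the given SMILES; locants below are those of the target (ring C1 carries the C7 unit, C2–C6 follow in SMILES order, chain C7–C11), β is the ring face carrying the C1 substituent, and for compounds 7–12 the names use carvone numbering.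

## Route

Step 1
Reactants: 2 L‑malic acid
Product: 3 (S)‑2‑(2,2‑dimethyl‑5‑oxo‑1,3‑dioxolan‑4‑yl)acetic acid
Conditions: 2,2‑dimethoxypropane, PPTS (cat.), rt
Reagents that add atoms: 2,2‑dimethoxypropane, COC(C)(C)OC
Why: Acid‑catalysed transacetalisation (acetonide formation) engages only the α‑hydroxy acid unit as the five‑membered dioxolanone, leaving the remote carboxylic acid free and the bought stereocenter untouched.

Step 2
Reactants: 3 (S)‑2‑(2,2‑dimethyl‑5‑oxo‑1,3‑dioxolan‑4‑yl)acetic acid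
Product: 5 (4S)‑4‑hydroxy‑5,5‑dimethyloxolan‑2‑one, via dihydroxy acid 4 (not isolated)
Conditions: MeMgBr (3.3 equiv), THF, −20 to 0 °C; then 2 M HCl, rt
Reagents that add atoms: methylmagnesium bromide, C[Mg]Br
Why: Grignard addition in which the magnesium carboxylate is inert while the activated dioxolanone carbonyl takes up two methyl groups with loss of acetone, after which acidification closes the γ‑lactone onto the new tertiary alcohol (lactonisation) without touching C10.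

Step 3
Reactants: 5 (4S)‑4‑hydroxy‑5,5‑dimethyloxolan‑2‑one
Product: 6 (4S)‑5,5‑dimethyloxolane‑2,4‑diol (lactol; both anomers)
Conditions: iBu2AlH (2.2 equiv), CH2Cl2, −78 °C; Rochelle salt work‑up
Reagents that add atoms: none
Why: Partial lactone reduction with iBu2AlH stops at the tetrahedral aluminium hemiacetal at −78 °C and gives the lactol, a latent γ‑hydroxy aldehyde.

Step 4
Reactants: 1 (S)‑(+)‑carvone
Product: 7 tert‑butyldimethyl{[(5R)‑2‑methyl‑5‑(prop‑1‑en‑2‑yl)cyclohexa‑1,3‑dien‑1‑yl]oxy}silane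
Conditions: tBuMe2SiOTf, Et3N, CH2Cl2, 0 °C to rt
Reagents that add atoms: tert‑butyldimethylsilyl trifluoromethanesulfonate, CC(C)(C)[Si](C)(C)OS(=O)(=O)C(F)(F)F
Why: Soft enolisation under equilibrating conditions gives the thermodynamic through‑conjugated silyl dienol ether by γ‑deprotonation, which leaves the carvone stereocenter untouched.

Step 5
Reactants: 7 tert‑butyldimethyl{[(5R)‑2‑methyl‑5‑(prop‑1‑en‑2‑yl)cyclohexa‑1,3‑dien‑1‑yl]oxy}silane
Product: 9 (4R,5S)‑4‑[(tert‑butyldimethylsilyl)oxy]‑2‑methyl‑5‑(prop‑1‑en‑2‑yl)cyclohex‑2‑en‑1‑one, via silylperoxy enone 8 (not isolated)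
Conditions: O2, tetraphenylporphyrin (cat.), white LEDs, CH2Cl2, −78 °C; then PPh3, −78 °C to rt
Reagents that add atoms: dioxygen, O=O
Why: Photosensitised singlet‑oxygen [4+2] cycloaddition to the 1‑silyloxy‑1,3‑diene on the face anti to the isopropenyl group, silatropic opening to the γ‑silylperoxy enone and phosphine deoxygenation of the peroxide (a vinylogous Rubottom‑type oxygenation) set the C2 oxygen trans to the C1 substituent.

Step 6
Reactants: 9 (4R,5S)‑4‑[(tert‑butyldimethylsilyl)oxy]‑2‑methyl‑5‑(prop‑1‑en‑2‑yl)cyclohex‑2‑en‑1‑one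
Product: 11 (4R,5R,6R)‑4‑[(tert‑butyldimethylsilyl)oxy]‑6‑hydroxy‑2‑methyl‑5‑(prop‑1‑en‑2‑yl)cyclohex‑2‑en‑1‑one, via lithium enolate 10 (not isolated)
Conditions: LiN(iPr)2, THF, −78 °C; then MoO5·pyridine·HMPA, −78 to −20 °C; aq. Na2SO3
Reagents that add atoms: oxodiperoxymolybdenum–pyridine–HMPA complex (MoOPH), O=[Mo]12(OO1)OO2.c1ccncc1.CN(C)P(=O)(N(C)C)N(C)C
Why: Kinetic α′‑deprotonation and Vedejs MoOPH enolate hydroxylation, with the oxidant approaching anti to the adjacent isopropenyl group, give the trans α′‑hydroxy ketone.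

Step 7
Reactants: 11 (4R,5R,6R)‑4‑[(tert‑butyldimethylsilyl)oxy]‑6‑hydroxy‑2‑methyl‑5‑(prop‑1‑en‑2‑yl)cyclohex‑2‑en‑1‑one
Product: 12 (1S,5R,6R)‑5‑[(tert‑butyldimethylsilyl)oxy]‑3‑methyl‑2‑oxo‑6‑(prop‑1‑en‑2‑yl)cyclohex‑3‑en‑1‑yl 2‑methylpropanoate
Conditions: iPrCO2H, PPh3, DIAD, toluene, 0 °C to rt
Reagents that add atoms: isobutyric acid, CC(C)C(=O)O
Why: Mitsunobu esterification of the activated α‑ketol proceeds by SN2 inversion and places the isobutyrate cis to the isopropenyl group, which is the C6β configuration of the target.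

Step 8
Reactants: 12 (1S,5R,6R)‑5‑[(tert‑butyldimethylsilyl)oxy]‑3‑methyl‑2‑oxo‑6‑(prop‑1‑en‑2‑yl)cyclohex‑3‑en‑1‑yl 2‑methylpropanoate
Product: 13 allylic alcohol: C3=C4 cyclohexene with C1β‑isopropenyl/C2α‑OTBS/C5β‑OH/C6β‑O‑isobutyrate
Conditions: NaBH4, CeCl3·7H2O, MeOH, −78 °C
Reagents that add atoms: none
Why: Luche 1,2‑reduction in which axial hydride attack anti to the axial α‑acyloxy group gives the equatorial C5β alcohol cis to the isobutyrate, the same sense as the carvone to cis‑carveol reduction.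

Step 9
Reactants: 13 allylic alcohol
Product: 14 3β,4β‑epoxide of 13
Conditions: VO(acac)2 (5 mol %), tBuOOH, CH2Cl2, 0 °C to rt
Reagents that add atoms: tert‑butyl hydroperoxide, CC(C)(C)OO
Why: Hydroxyl‑directed vanadium‑catalysed epoxidation (Sharpless–Michaelson type) delivers oxygen to the allylic‑alcohol olefin syn to the C5 hydroxyl and anti to the C2 silyl ether, and does not touch the isopropenyl group.

Step 10
Reactants: 14 3β,4β‑epoxide
Product: 15 C3α‑angelate C4β,C5β‑diol (C1β‑isopropenyl/C2α‑OTBS/C4α‑methyl/C6β‑O‑isobutyrate)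
Conditions: angelic acid (3 equiv), Ti(OiPr)4 (1.5 equiv), CH2Cl2, rt
Reagents that add atoms: angelic acid [(Z)‑2‑methylbut‑2‑enoic acid], OC(=O)/C(C)=C\C
Why: Titanium‑assisted opening of the 2,3‑epoxy alcohol by the carboxylic acid at the distal, secondary carbon (trans‑diaxial, Fürst–Plattner) inverts C3 to the α‑angelate and leaves the tertiary C4β oxygen as the free alcohol.

Step 11
Reactants: 15 C3α‑angelate C4β,C5β‑diol
Product: 16 C5β‑acetate of 15
Conditions: Ac2O, pyridine, DMAP (cat.), CH2Cl2, 0 °C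
Reagents that add atoms: acetic anhydride, CC(=O)OC(C)=O
Why: Esterification in which only the secondary C5 hydroxyl is acylated under these mild conditions, while the axial tertiary C4 alcohol is not.

Step 12
Reactants: 16 C5β‑acetate
Product: 17 C4‑O‑trimethylsilyl ether of 16
Conditions: 1‑(trimethylsilyl)imidazole, CH2Cl2, rt
Reagents that add atoms: 1‑(trimethylsilyl)imidazole, C[Si](C)(C)n1ccnc1
Why: Silylation with a neutral, powerful silyl donor caps the tertiary alcohol so that no alkoxide is formed next to the esters in step 14.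

Step 13
Reactants: 17 C4‑O‑trimethylsilyl ether
Product: 19 methyl ketone (C1β‑acetyl compound), via ozonide 18 (not isolated)
Conditions: O3, CH2Cl2, −78 °C (Sudan Red end point); then PPh3, −78 °C to rt
Reagents that add atoms: ozone, [O-][O+]=O
Why: Ozonolysis cleaves the electron‑rich 1,1‑disubstituted olefin far faster than the conjugated angelate, and phosphine reduction of the ozonide gives the methyl ketone.

Step 14
Reactants: 19 methyl ketone
Product: 21 enol triflate: C1β‑[1‑(trifluoromethanesulfonyloxy)ethenyl] compound, via potassium enolate 20 (not isolated)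
Conditions: KN(SiMe3)2 (1.2 equiv), THF, −78 °C; then PhNTf2
Reagents that add atoms: N‑phenylbis(trifluoromethanesulfonimide), O=S(=O)(N(c1ccccc1)S(=O)(=O)C(F)(F)F)C(F)(F)F
Why: Kinetic deprotonation of the methyl group by the hindered amide base and O‑sulfonylation give the terminal enol triflate, turning the former methyl into the exocyclic methylene.

Step 15
Reactants: 21 enol triflate; 6 (4S)‑5,5‑dimethyloxolane‑2,4‑diol
Product: 22 enone: C1β‑[(5S)‑5,6‑dihydroxy‑6‑methyl‑3‑oxohept‑1‑en‑2‑yl] compound (open form of its cyclic hemiketal)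
Conditions: [Ir(dF(CF3)ppy)2(dtbbpy)]PF6 (1 mol %), NiBr2·glyme (10 mol %), 4,4′‑di‑tert‑butyl‑2,2′‑bipyridine (10 mol %), quinuclidine (20 mol %), K2CO3, 1,4‑dioxane, blue LEDs, rt
Reagents that add atoms: none
Why: Proposed new method: a nickel/photoredox/hydrogen‑atom‑transfer coupling of a formyl (lactol) C–H bond with an alkenyl triflate, in which the photoexcited iridium complex oxidises quinuclidine to its radical cation, this abstracts the hydridic C–H of the ring‑opened hydroxy aldehyde form of 6 (or of its hemiacetal carbon, which leads to the same product), the acyl radical is captured by the alkenylnickel triflate formed by oxidative addition of zerovalent nickel into 21, and reductive elimination from trivalent nickel forges the C7–C8 bond as the α‑methylene ketone without creating or touching a stereocenter; the closest known reaction type is the nickel/photoredox/quinuclidine C–H arylation of aldehydes with aryl bromides, which has not been shown with alkenyl triflates or lactols.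

Step 16
Reactants: 22 enone
Product: 23 syn‑diol: C1β‑[(3R,5S)‑3,5,6‑trihydroxy‑6‑methylhept‑1‑en‑2‑yl] compound
Conditions: Et2BOMe, NaBH4, THF/MeOH (4:1), −78 °C; AcOH, MeOH co‑evaporation
Reagents that add atoms: none
Why: Narasaka–Prasad reduction in which the diethylboron chelate of the β‑hydroxy ketone takes up external hydride through a half‑chair and gives the 1,3‑syn diol, so the C10 stereocenter sets C8 as R.

Step 17
Reactants: 23 syn‑diol
Product: 24 C10 isobutyrate of 23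
Conditions: Me2SnCl2 (5 mol %), iPrCOCl (1.1 equiv), iPr2NEt, THF, 0 °C
Reagents that add atoms: isobutyryl chloride, CC(C)C(Cl)=O
Why: Tin‑catalysed regioselective acylation in which the five‑membered stannylene of the C10/C11 1,2‑diol activates the secondary C10 oxygen, while the isolated C8 hydroxyl and the tertiary hydroxyl do not react.

Step 18
Reactants: 24 C10 isobutyrate
Product: 25 CNP0139270.1
Conditions: HF·pyridine, pyridine, THF, 0 °C to rt
Reagents that add atoms: none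
Why: Fluoride‑mediated desilylation under buffered, weakly acidic conditions removes both silyl ethers without acyl migration or ester cleavage.

## Compound list

1 | (S)‑(+)‑carvone, (5S)‑2‑methyl‑5‑(prop‑1‑en‑2‑yl)cyclohex‑2‑en‑1‑one | C=C(C)[C@H]1CC=C(C)C(=O)C1 | starting material
2 | L‑malic acid, (2S)‑2‑hydroxybutanedioic acid | OC(=O)C[C@H](O)C(=O)O | starting material
3 | (S)‑2‑(2,2‑dimethyl‑5‑oxo‑1,3‑dioxolan‑4‑yl)acetic acid | OC(=O)C[C@H]1C(=O)OC(C)(C)O1 | intermediate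
4 | (3S)‑3,4‑dihydroxy‑4‑methylpentanoic acid (not isolated) | OC(=O)C[C@H](O)C(C)(C)O | intermediate
5 | (4S)‑4‑hydroxy‑5,5‑dimethyloxolan‑2‑one | O=C1C[C@H](O)C(C)(C)O1 | intermediate
6 | (4S)‑5,5‑dimethyloxolane‑2,4‑diol (lactol, both anomers) | OC1C[C@H](O)C(C)(C)O1 | intermediate
7 | tert‑butyldimethyl{[(5R)‑2‑methyl‑5‑(prop‑1‑en‑2‑yl)cyclohexa‑1,3‑dien‑1‑yl]oxy}silane | C=C(C)[C@H]1C=CC(C)=C(O[Si](C)(C)C(C)(C)C)C1 | intermediate
8 | (4R,5S)‑4‑[(tert‑butyldimethylsilyl)peroxy]‑2‑methyl‑5‑(prop‑1‑en‑2‑yl)cyclohex‑2‑en‑1‑one (not isolated) | C=C(C)[C@H]1[C@H](OO[Si](C)(C)C(C)(C)C)C=C(C)C(=O)C1 | intermediate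
9 | (4R,5S)‑4‑[(tert‑butyldimethylsilyl)oxy]‑2‑methyl‑5‑(prop‑1‑en‑2‑yl)cyclohex‑2‑en‑1‑one (silyloxy trans to isopropenyl) | C=C(C)[C@H]1[C@H](O[Si](C)(C)C(C)(C)C)C=C(C)C(=O)C1 | intermediate
10 | lithium α′‑enolate of 9 (not isolated) | C=C(C)[C@H]1[C@H](O[Si](C)(C)C(C)(C)C)C=C(C)C(O[Li])=C1 | intermediate
11 | (4R,5R,6R)‑4‑[(tert‑butyldimethylsilyl)oxy]‑6‑hydroxy‑2‑methyl‑5‑(prop‑1‑en‑2‑yl)cyclohex‑2‑en‑1‑one (6‑OH trans to isopropenyl) | C=C(C)[C@H]1[C@H](O[Si](C)(C)C(C)(C)C)C=C(C)C(=O)[C@@H]1O | intermediate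
12 | (1S,5R,6R)‑5‑[(tert‑butyldimethylsilyl)oxy]‑3‑methyl‑2‑oxo‑6‑(prop‑1‑en‑2‑yl)cyclohex‑3‑en‑1‑yl 2‑methylpropanoate (ester cis to isopropenyl) | C=C(C)[C@H]1[C@H](O[Si](C)(C)C(C)(C)C)C=C(C)C(=O)[C@H]1OC(=O)C(C)C | intermediate
13 | allylic alcohol: C3=C4 cyclohexene, C1β‑isopropenyl, C2α‑OTBS, C4‑methyl, C5β‑OH, C6β‑O‑isobutyrate | C=C(C)[C@H]1[C@H](O[Si](C)(C)C(C)(C)C)C=C(C)[C@@H](O)[C@H]1OC(=O)C(C)C | intermediate
14 | 3β,4β‑epoxide of 13 (epoxide oxygen cis to the C5 hydroxyl) | C=C(C)[C@H]1[C@H](O[Si](C)(C)C(C)(C)C)[C@H]2O[C@@]2(C)[C@@H](O)[C@H]1OC(=O)C(C)C | intermediate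
15 | cyclohexane with C1β‑isopropenyl, C2α‑OTBS, C3α‑O‑angelate, C4β‑OH/C4α‑methyl, C5β‑OH, C6β‑O‑isobutyrate | C=C(C)[C@H]1[C@H](O[Si](C)(C)C(C)(C)C)[C@H](OC(=O)/C(C)=C\C)[C@@](C)(O)[C@@H](O)[C@H]1OC(=O)C(C)C | intermediate
16 | C5β‑acetate of 15 | C=C(C)[C@H]1[C@H](O[Si](C)(C)C(C)(C)C)[C@H](OC(=O)/C(C)=C\C)[C@@](C)(O)[C@@H](OC(C)=O)[C@H]1OC(=O)C(C)C | intermediate
17 | C4‑O‑trimethylsilyl ether of 16 | C=C(C)[C@H]1[C@H](O[Si](C)(C)C(C)(C)C)[C@H](OC(=O)/C(C)=C\C)[C@@](C)(O[Si](C)(C)C)[C@@H](OC(C)=O)[C@H]1OC(=O)C(C)C | intermediate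
18 | ozonide (3‑methyl‑1,2,4‑trioxolan‑3‑yl at C1) of 17 (not isolated) | CC2(OOCO2)[C@H]1[C@H](O[Si](C)(C)C(C)(C)C)[C@H](OC(=O)/C(C)=C\C)[C@@](C)(O[Si](C)(C)C)[C@@H](OC(C)=O)[C@H]1OC(=O)C(C)C | intermediate
19 | methyl ketone: C1β‑acetyl compound with the ring substituents of 17 | CC(=O)[C@H]1[C@H](O[Si](C)(C)C(C)(C)C)[C@H](OC(=O)/C(C)=C\C)[C@@](C)(O[Si](C)(C)C)[C@@H](OC(C)=O)[C@H]1OC(=O)C(C)C | intermediate
20 | potassium enolate of 19 at the methyl group (not isolated) | C=C(O[K])[C@H]1[C@H](O[Si](C)(C)C(C)(C)C)[C@H](OC(=O)/C(C)=C\C)[C@@](C)(O[Si](C)(C)C)[C@@H](OC(C)=O)[C@H]1OC(=O)C(C)C | intermediate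
21 | enol triflate: C1β‑[1‑(trifluoromethanesulfonyloxy)ethenyl] compound | C=C(OS(=O)(=O)C(F)(F)F)[C@H]1[C@H](O[Si](C)(C)C(C)(C)C)[C@H](OC(=O)/C(C)=C\C)[C@@](C)(O[Si](C)(C)C)[C@@H](OC(C)=O)[C@H]1OC(=O)C(C)C | intermediate
22 | enone: C1β‑[(5S)‑5,6‑dihydroxy‑6‑methyl‑3‑oxohept‑1‑en‑2‑yl] compound (open form; in equilibrium with the five‑membered hemiketal) | C=C([C@H]1[C@H](O[Si](C)(C)C(C)(C)C)[C@H](OC(=O)/C(C)=C\C)[C@@](C)(O[Si](C)(C)C)[C@@H](OC(C)=O)[C@H]1OC(=O)C(C)C)C(=O)C[C@H](O)C(C)(C)O | intermediate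
23 | syn‑diol: C1β‑[(3R,5S)‑3,5,6‑trihydroxy‑6‑methylhept‑1‑en‑2‑yl] compound | C=C([C@H]1[C@H](O[Si](C)(C)C(C)(C)C)[C@H](OC(=O)/C(C)=C\C)[C@@](C)(O[Si](C)(C)C)[C@@H](OC(C)=O)[C@H]1OC(=O)C(C)C)[C@H](O)C[C@H](O)C(C)(C)O | intermediate
24 | C10 isobutyrate of 23 (C2‑OTBS and C4‑OTMS still in place) | C=C([C@H]1[C@H](O[Si](C)(C)C(C)(C)C)[C@H](OC(=O)/C(C)=C\C)[C@@](C)(O[Si](C)(C)C)[C@@H](OC(C)=O)[C@H]1OC(=O)C(C)C)[C@H](O)C[C@H](OC(=O)C(C)C)C(C)(C)O | intermediate
25 | CNP0139270.1: cyclohexane (1S,2S,3S,4R,5S,6S) with 2‑OH, 3‑O‑angelate, 4‑OH/4‑CH3, 5‑OAc, 6‑O‑isobutyrate and at C1 the (3R,5S)‑3,6‑dihydroxy‑6‑methyl‑5‑(isobutyryloxy)hept‑1‑en‑2‑yl chain | C=C([C@H]1[C@H](O)[C@H](OC(=O)/C(C)=C\C)[C@@](C)(O)[C@@H](OC(C)=O)[C@H]1OC(=O)C(C)C)[C@H](O)C[C@H](OC(=O)C(C)C)C(C)(C)O | target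

## Step count and risks

Total: 18 steps. Longest linear sequence: 15 steps (steps 4–18 from (S)‑carvone 1); the three‑step side‑chain branch from 2 joins at step 15.

Steps most likely to fail:

- **Step 7 (Mitsunobu inversion of ketol 11).** Risks are elimination towards the cross‑conjugated dienone (then phenol) and slow SN2 next to the isopropenyl‑bearing carbon. Fallback: set out from enone 9; LiN(iPr)2 then N‑bromosuccinimide at −78 °C gives the α′‑bromo ketone F1 (bromine trans to isopropenyl). CsO2CiPr in DMF at 0 °C displaces bromide with inversion and gives 12, where the route resumes.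

- **Step 15 (proposed new acyl C–H alkenylation).** Risks are hydrogen abstraction at the carbinol C–H of 6, addition of the acyl radical to the product enone, and slow oxidative addition at the hindered triflate. Fallback with known chemistry: set out from 21 and 6; a Nozaki–Hiyama–Kishi coupling (CrCl2, NiCl2 cat., DMF/THF, rt) gives the allylic alcohols F2 as a mixture at C8. MnO2 in CH2Cl2 oxidises only the allylic alcohol and returns enone 22, where the route resumes.

- **Step 17 (regioselective acylation of triol 23).** Risk is competing acylation of the allylic C8 hydroxyl. Fallback: set out from 23; Et3SiOTf (1.05 equiv), 2,6‑lutidine, −78 °C silylates the less hindered C8 hydroxyl and gives the triethylsilyl ether F3. Isobutyric anhydride, DMAP and Et3N then acylate C10 to give the ester F4. The HF·pyridine conditions of step 18 remove all three silyl groups and give 25.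

## Further compounds

F1 | step 7 | (4R,5S,6R)‑6‑bromo‑4‑[(tert‑butyldimethylsilyl)oxy]‑2‑methyl‑5‑(prop‑1‑en‑2‑yl)cyclohex‑2‑en‑1‑one (bromine trans to isopropenyl) | C=C(C)[C@H]1[C@H](O[Si](C)(C)C(C)(C)C)C=C(C)C(=O)[C@@H]1Br
F2 | step 15 | allylic alcohols: C8 epimer mixture of the 3,5,6‑trihydroxy‑6‑methylhept‑1‑en‑2‑yl compound (ring substituents as in 21) | C=C([C@H]1[C@H](O[Si](C)(C)C(C)(C)C)[C@H](OC(=O)/C(C)=C\C)[C@@](C)(O[Si](C)(C)C)[C@@H](OC(C)=O)[C@H]1OC(=O)C(C)C)C(O)C[C@H](O)C(C)(C)O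
F3 | step 17 | C8‑O‑triethylsilyl ether of 23 | C=C([C@H]1[C@H](O[Si](C)(C)C(C)(C)C)[C@H](OC(=O)/C(C)=C\C)[C@@](C)(O[Si](C)(C)C)[C@@H](OC(C)=O)[C@H]1OC(=O)C(C)C)[C@H](O[Si](CC)(CC)CC)C[C@H](O)C(C)(C)O
F4 | step 17 | C10 isobutyrate of F3 | C=C([C@H]1[C@H](O[Si](C)(C)C(C)(C)C)[C@H](OC(=O)/C(C)=C\C)[C@@](C)(O[Si](C)(C)C)[C@@H](OC(C)=O)[C@H]1OC(=O)C(C)C)[C@H](O[Si](CC)(CC)CC)C[C@H](OC(=O)C(C)C)C(C)(C)O
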